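The runs were generated by integration for substances that don't exist, and the scatter is random.

I decide to reckon the flask by its equivalents, the incoming ligand charged per starting complex, and not by the clock: 1.50 in the flask against 2.23 in the north-east run.

| flask | starting complex | incoming ligand | remark | time |
|---|---|---|---|---|
| north-east | 0.13 M | 0.29 M | run made earlier |  |
| flask | 0.13 M | 0.195 M |  | 6.0 d |

- north-east (time / h: complex with two exchanged / %, starting complex / %): 2.50: 9.9, 80.0; 8.00: 21.4, 54.9; 12.0: 25.0, 44.5; 20.0: 24.0, 29.6; 30.0: 22.0, 19.9

(each reading ± 0.5 percentage points)

- time up to 6.0 d at which complex with two exchanged stands highest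
- the amount of complex with two exchanged, in percent of the starting complex charged, at that time

I turn the question round and ask what must be true for the flask's peak of complex with two exchanged to keep its north-east height. That height holds if every step is first order in [incoming ligand], none runs back and that ligand lasts to the peak, but no earlier run changes its charge, so the readings cannot test this and what I reckon here is a guess. At 12.0 h, where the north-east reading stands highest at 25.0%, 44.5% of the starting complex remains, so by these readings at least 0.105 M of incoming ligand has gone, one for each complex lost and a second for each complex with two exchanged. That is 36.1% of the north-east charge but half of the flask's. As my guess I carry 11.2%, the peak yield per equivalent, which is the highest north-east reading of complex with two exchanged divided by the equivalents charged in that run. Taking it as unchanged with the starting complex held at 0.13 M, I expect 16.8% in the flask.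

The forecast gives 25% at 1.1 d, holding that “the peak height stays about the same”, so its height stands above mine.

The flask gives 17.8% at 0.673 d.

    starting complex + incoming ligand ⇌ leaving ligand + complex with one exchanged (K = 32.0, k = 8.80 × 10⁻⁵ L mol⁻¹ s⁻¹)
    complex with one exchanged + incoming ligand ⇌ leaving ligand + complex with two exchanged (K = 0.590, k = 8.60 × 10⁻⁴ L mol⁻¹ s⁻¹)
    complex with two exchanged + incoming ligand ⇌ leaving ligand + complex with three exchanged (K = 1.10, k = 3.00 × 10⁻⁵ L mol⁻¹ s⁻¹)
    complex with three exchanged + incoming ligand ⇌ leaving ligand + complex with four exchanged (K = 12.0, k = 5.60 × 10⁻⁵ L mol⁻¹ s⁻¹)

Changing the incoming ligand charge from the north-east run moves the highest amount from 24.1% to 17.8%, while the time limit changed by itself leaves 24.1%. Per equivalent the flask holds 11.8%, beside the 11.2% I carried, and for the neighbour charged with 0.12 M of incoming ligand, 0.923 equiv, my figure gives 10.3%, while that neighbour's peak stands at 11.6%.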